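The readings were computed with constants of no real substance; noise was put on by code.

Monomer in chains is the product we count, so I reckon from the part of the charge that has reached chains in the runs.

in all of them: free monomer 2.6 M
- winter: transfer agent 0.26 M; initiator 2.8 mol%; temperature 30 °C; run made earlier
- dusk: transfer agent 0.26 M; initiator 4.4 mol%; temperature 50 °C; run made earlier
- autumn: transfer agent 0.13 M; initiator 2 mol%; temperature 30 °C; run made earlier
- beta: transfer agent 0.260 M; initiator 2 mol%; temperature 35 °C; time 3.0 h
- theta: transfer agent 0.260 M; initiator 2 mol%; temperature 65 °C; time 3.0 h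
- zeta: transfer agent 0.260 M; initiator 2 mol%; temperature 50 °C; time 3.0 h

winter run (percent of the free monomer charged)

| time / h | monomer in chains / % | free monomer / % |
|---|---|---|
| 0.333 | 26.3 | 64.9 |
| 0.833 | 61.5 | 26.3 |
| 1.50 | 77.4 | 7.4 |
| 2.50 | 83.8 | 0.7 |

dusk run (percent of the free monomer charged)

| time / min | monomer in chains / % | free monomer / % |
|---|---|---|
| 10.0 | 60.6 | 14.4 |
| 25.0 | 75.4 | 3.8 |
| 40.0 | 79.2 | 2.2 |
| 80.0 | 84.3 | 2.2 |

autumn run (percent of the free monomer charged)

| time / h | monomer in chains / % | free monomer / % |
|---|---|---|
| 0.333 | 19.2 | 73.9 |
| 0.833 | 51.3 | 35.0 |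
| 1.50 | 71.8 | 12.0 |
| 2.50 | 81.1 | 1.7 |

(each reading ± 1 percentage point)

- the best flask by amount of monomer in chains, in percent of the free monomer charged; "all alike" if 1.5 percentage points covers them all (beta / theta / zeta / all alike)
- amount of monomer in chains at the end, in percent of the free monomer charged, beta
- amount of monomer in chains at the end, in percent of the free monomer charged, theta
- amount of monomer in chains at the end, in percent of the free monomer charged, zeta

**What do you measure a recipe by?** By its chain reach: the logarithm to base ten of the charge over what is not in chains, so one unit of reach means the part outside chains has shrunk tenfold. Winter ends at 83.8% in chains, a reach of 0.790. Dusk ends at 84.3%, a reach of 0.804.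

**How do you bring those runs to 2 mol% of initiator?** I multiply reach by the square root of the loading ratio. At 1.50 h, winter's reach is 1.17 times autumn's, and the root of their loadings is 1.18.

**But winter and autumn also differ in transfer agent.** Yes, so the root is a reading and not a law. The scaled reach is 0.668 at 30 °C from winter and 0.542 at 50 °C from dusk. The second figure is my estimate, read from dusk's last reading, of the chain reach of a 2 mol% recipe at 50 °C.

**And temperature?** I draw a straight line in reach through those two figures. Beta gets 0.637, or 76.9% in chains. Zeta gets 71.3%. Theta gets 0.448, or 64.3%.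

**Which figure is shakiest?** Theta's, since 65 °C lies above both runs that carry the line. Still, I commit to beta, ahead of zeta by 5.6 percentage points, which exceeds the margin.

The forecast also names beta, with 87%, 62% and 85.5% for beta, theta and zeta, but says “beta narrowly leads zeta”, and its zeta stands above mine. The flasks give beta as best, with 77.5% for beta, 53.7% for theta and 68.9% for zeta.

    free monomer ⇌ dormant form (K = 2.80, k = 0.0520 /min, Ea = 102 kJ/mol, ΔH = 1.00 kJ/mol)
    living end + transfer agent → dead chain (kL = 0.140 /M/min, Ea = 76.0 kJ/mol)
    free monomer → uncatalysed product (k = 0.00160 /min, Ea = 94.0 kJ/mol)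
    initiator → spent initiator (k = 0.0270 /min, Ea = 101 kJ/mol)
    free monomer + living end → monomer in chains + living end, rate k5*[living end]*[free monomer] (k = 2.50 /M/min, Ea = 57.0 kJ/mol)
    free monomer + initiator → living end + monomer in chains (k = 0.120 /M/min, Ea = 75.0 kJ/mol)
    (constants at 50 °C)

Zeta's reach is 0.507 against 0.542, while theta's is 0.334 against 0.448. For the neighbour of zeta with 0.10 M of transfer agent, 0.542 times the root of the transfer agent ratio gives 0.874, and its simulated 85.3% is a reach of 0.833. In zeta, the passing into chains had 74% of its turnover behind it at 0.300 h, and initiator was down to 0.141% of its charge at 1.50 h. From then to 3.00 h, monomer in chains moved from 67.3% to 68.9% as living end fell to 1.97 × 10⁻⁴ M, leaving 20.8% as dormant form.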